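**Retrosynthetic overview**

- The strategy rests on ring B (C4a, C5, C6, C7, C8, C8a of the chromanone), a fully substituted phloroglucinol. Its oxygens at C5, C7 and C8a must be distinguishable so that ring C can close only through the oxygen on C8a.
- Ring B is disconnected into a cyclobutenone and a siloxyalkyne. Their benzannulation forms C7–C8, C4a–C8a and C6–C7 and delivers C7–OH, C5–OEt and C8a–OSi(i-Pr)3 in one operation; the C8 methylene bridge to ring A arrives as the alkyne substituent.
- The siloxyalkyne comes from the ring A arylacetate (ester homologation to an ynolate, O-silylation); the cyclobutenone comes from methylketene and ethoxyacetylene.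
- After the annulation, the isobutyryl group is placed on ring A by directed lithiation, not by electrophilic substitution, because C4a of ring B is still open at that stage. Desilylation, acylation at C4a with oxa-Michael closure from O–C8a, and BCl3 cleavage of the three carbonyl-flanked ethers finish the route.
- Ring order: ring A (purchased), ring B (benzannulation), ring C (chromanone closure).

Key step: step 5

Remark: the target has no stereocentre; 4, 13, 15 and 17 are racemic and their stereocentres are erased later. Positions of ring B and ring C are given in chromanone numbering throughout.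

**Step 1**
Reactants: 1 2,4,6-trimethoxytoluene; 2 ethyl chlorooxoacetate
Product: 3 ethyl 2-oxo-2-(2,4,6-trimethoxy-3-methylphenyl)acetate
Conditions: TiCl4 (1.1 equiv), CH2Cl2, −20 → 0 °C
Reagents that add atoms: none
Why: Friedel–Crafts acylation; the two unsubstituted carbons of 1 are equivalent and each is activated by three methoxy groups, and the keto ester group slows a second acylation.

**Step 2**
Reactants: 3 ethyl 2-oxo-2-(2,4,6-trimethoxy-3-methylphenyl)acetate
Product: 5 ethyl 2-(2,4,6-trimethoxy-3-methylphenyl)acetate, via hydroxy ester 4 (not isolated)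
Conditions: Et3SiH (3 equiv), CF3CO2H, CH2Cl2, 0 °C → rt
Reagents that add atoms: none
Why: Ionic hydrogenation of an electron-rich aryl ketone; hydride reduces the protonated ketone to racemic 4, whose benzylic cation, stabilised by the trimethoxyaryl ring, takes a second hydride, so the stereocentre of 4 disappears.

**Step 3**
Reactants: 5 ethyl 2-(2,4,6-trimethoxy-3-methylphenyl)acetate; 6 dibromomethane
Product: 9 triisopropyl{[3-(2,4,6-trimethoxy-3-methylphenyl)prop-1-yn-1-yl]oxy}silane, via lithium dibromoenolate 7 (not isolated), via lithium ynolate 8 (not isolated)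
Conditions: 6 (2.2 equiv), lithium 2,2,6,6-tetramethylpiperidide (2.2 equiv), THF, −78 °C; n-BuLi, −78 → 0 °C; i-Pr3SiCl, −78 °C → rt
Reagents that add atoms: chlorotriisopropylsilane, CC(C)[Si](Cl)(C(C)C)C(C)C
Why: Kowalski ester homologation; LiCHBr2 should add to the ester at −78 °C faster than it enolises it, enolate 7 undergoes bromine–lithium exchange and 1,2-shift of the arylmethyl group to ynolate 8, and the bulky chlorosilane silylates 8 on oxygen.

**Step 4**
Reactants: 10 propionyl chloride; 11 ethoxyacetylene
Product: 13 3-ethoxy-4-methylcyclobut-2-en-1-one (racemic), via methylketene 12 (not isolated)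
Conditions: Et3N, Et2O, 0 °C → rt, slow addition of 10 to 11 (excess)
Reagents that add atoms: none
Why: Dehydrochlorination gives 12, which undergoes a thermal [2+2] ketene–alkyne cycloaddition with the ynol ether, its carbonyl carbon bonding to the unsubstituted alkyne carbon; C4 forms racemic, should not be shifted by base because its enolate would be a cyclobutadienolate, and is erased in step 5.

**Step 5**
Reactants: 9 triisopropyl{[3-(2,4,6-trimethoxy-3-methylphenyl)prop-1-yn-1-yl]oxy}silane; 13 3-ethoxy-4-methylcyclobut-2-en-1-one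
Product: 18 3-ethoxy-2-methyl-6-[(2,4,6-trimethoxy-3-methylphenyl)methyl]-5-(triisopropylsilyloxy)phenol, via vinylketene 14 (not isolated), via vinylcyclobutenone 15 (not isolated), via dienylketene 16 (not isolated), via cyclohexadienone 17 (not isolated)
Conditions: toluene, 80 → 110 °C, sealed tube, argon, 13 in slight excess
Reagents that add atoms: none
Why: Heating opens 13 by 4π-electrocyclic cleavage of its C1–C4 bond to vinylketene 14, which adds across siloxyalkyne 9 in a [2+2] cycloaddition (forming C7–C8 and C4a–C8a) to give vinylcyclobutenone 15; 15 opens in the same way to dienylketene 16, which closes to cyclohexadienone 17, and 17 enolises to phenol 18. The closest known reaction type is the Danheiser benzannulation of cyclobutenones with siloxyalkynes, which gives resorcinol monosilyl ethers in this manner. Ring B is closed by a thermal disrotatory 6π-electrocyclisation of 16 that forms the C6–C7 bond, and the hydrogen on C6, inherited from C4 of 13, allows the final tautomerisation. No stereocentre survives, since those of 13, 15 and 17 are erased on aromatisation. The one selectivity needed is the orientation of the ketene–alkyne cycloaddition, and the polarisation of 9 secures it: its nucleophilic carbon (C8, carrying the arylmethyl group) attacks the electrophilic ketene carbon (C7), so the oxygen-bearing carbon becomes C8a and bonds to C4a. The three oxygens of ring B should therefore emerge as free hydroxyl (C7), ethyl ether (C5) and silyl ether (C8a), and the hindered C7 hydroxyl is a poor trap for 14.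

**Step 6**
Reactants: 18 3-ethoxy-2-methyl-6-[(2,4,6-trimethoxy-3-methylphenyl)methyl]-5-(triisopropylsilyloxy)phenol; 19 N-methoxy-N,2-dimethylpropanamide
Product: 21 1-{3-[(4-ethoxy-2-hydroxy-3-methyl-6-(triisopropylsilyloxy)phenyl)methyl]-2,4,6-trimethoxy-5-methylphenyl}-2-methylpropan-1-one, via dilithio species 20 (not isolated)
Conditions: n-BuLi (2.4 equiv), THF, 0 °C → rt; 19, −78 → 0 °C; aq NH4Cl
Reagents that add atoms: none
Why: Directed ortho-metalation then Weinreb ketone synthesis; the first equivalent of n-BuLi makes the C7 phenoxide, which shuts down ring B (C4a is para to the oxido group and the bulky silyl ether does not direct), the second lithiates the ring A carbon between two methoxy groups, and the N-methoxy-N-methylamide should acylate this aryllithium once only.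

**Step 7**
Reactants: 21 1-{3-[(4-ethoxy-2-hydroxy-3-methyl-6-(triisopropylsilyloxy)phenyl)methyl]-2,4,6-trimethoxy-5-methylphenyl}-2-methylpropan-1-one
Product: 22 1-{3-[(4-ethoxy-2,6-dihydroxy-3-methylphenyl)methyl]-2,4,6-trimethoxy-5-methylphenyl}-2-methylpropan-1-one
Conditions: Bu4NF, THF, 0 °C; aq NH4Cl; handled under argon
Reagents that add atoms: none
Why: Fluoride-induced cleavage of the aryl silyl ether frees the C8a hydroxyl while the C5 ethyl ether and all methyl ethers stay.

**Step 8**
Reactants: 22 1-{3-[(4-ethoxy-2,6-dihydroxy-3-methylphenyl)methyl]-2,4,6-trimethoxy-5-methylphenyl}-2-methylpropan-1-one; 23 3,3-dimethylacrylic acid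
Product: 25 5-ethoxy-7-hydroxy-2,2,6-trimethyl-8-{[2,4,6-trimethoxy-3-methyl-5-(2-methylpropanoyl)phenyl]methyl}chroman-4-one, via aryl enone 24 (not isolated)
Conditions: 23 (1.2 equiv), P2O5 in MeSO3H (1:10 w/w, Eaton's reagent), 50 °C
Reagents that add atoms: none
Why: Friedel–Crafts acylation at C4a, the only unsubstituted aromatic carbon left in the molecule, gives enone 24, and 6-endo-trig oxa-Michael addition of the C8a hydroxyl, the only free oxygen ortho to the new ketone, closes ring C; no stereocentre is formed.

**Step 9**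
Reactants: 25 5-ethoxy-7-hydroxy-2,2,6-trimethyl-8-{[2,4,6-trimethoxy-3-methyl-5-(2-methylpropanoyl)phenyl]methyl}chroman-4-one
Product: 26 Mallopallidol, 8-{[2,4-dihydroxy-6-methoxy-5-methyl-3-(2-methylpropanoyl)phenyl]methyl}-5,7-dihydroxy-2,2,6-trimethylchroman-4-one
Conditions: BCl3 (6 equiv), CH2Cl2, −78 → 0 °C; aqueous work-up
Reagents that add atoms: none
Why: Chelation-assisted ether cleavage by BCl3; the two methoxy groups ortho to the isobutyryl ketone and the C5 ethoxy group peri to the chromanone carbonyl should be dealkylated at low temperature, where the remaining ring A methoxy group, which has no carbonyl neighbour, should be left.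

**Compound list**

1 | 2,4,6-trimethoxytoluene | COc1cc(OC)c(C)c(OC)c1 | starting material
2 | ethyl chlorooxoacetate | CCOC(=O)C(=O)Cl | starting material
3 | ethyl 2-oxo-2-(2,4,6-trimethoxy-3-methylphenyl)acetate | CCOC(=O)C(=O)c1c(OC)cc(OC)c(C)c1OC | intermediate
4 | ethyl 2-hydroxy-2-(2,4,6-trimethoxy-3-methylphenyl)acetate (racemic, not isolated) | CCOC(=O)C(O)c1c(OC)cc(OC)c(C)c1OC | intermediate
5 | ethyl 2-(2,4,6-trimethoxy-3-methylphenyl)acetate | CCOC(=O)Cc1c(OC)cc(OC)c(C)c1OC | intermediate
6 | dibromomethane | BrCBr | starting material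
7 | lithium 1,1-dibromo-3-(2,4,6-trimethoxy-3-methylphenyl)prop-1-en-2-olate (not isolated) | [Li+].[O-]C(Cc1c(OC)cc(OC)c(C)c1OC)=C(Br)Br | intermediate
8 | lithium 3-(2,4,6-trimethoxy-3-methylphenyl)prop-1-yn-1-olate (not isolated) | [Li+].[O-]C#CCc1c(OC)cc(OC)c(C)c1OC | intermediate
9 | triisopropyl{[3-(2,4,6-trimethoxy-3-methylphenyl)prop-1-yn-1-yl]oxy}silane | COc1cc(OC)c(C)c(OC)c1CC#CO[Si](C(C)C)(C(C)C)C(C)C | intermediate
10 | propionyl chloride | CCC(=O)Cl | starting material
11 | ethoxyacetylene | CCOC#C | starting material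
12 | methylketene (not isolated) | CC=C=O | intermediate
13 | 3-ethoxy-4-methylcyclobut-2-en-1-one (racemic) | CCOC1=CC(=O)C1C | intermediate
14 | 3-ethoxypenta-1,3-dien-1-one (not isolated; C3=C4 geometry immaterial) | CCOC(=CC)C=C=O | intermediate
15 | 4-(1-ethoxyprop-1-en-1-yl)-3-(triisopropylsilyloxy)-2-[(2,4,6-trimethoxy-3-methylphenyl)methyl]cyclobut-2-en-1-one (racemic, not isolated) | O=C1C(Cc2c(OC)cc(OC)c(C)c2OC)=C(O[Si](C(C)C)(C(C)C)C(C)C)C1C(OCC)=CC | intermediate
16 | (3E)-5-ethoxy-3-(triisopropylsilyloxy)-2-[(2,4,6-trimethoxy-3-methylphenyl)methyl]hepta-1,3,5-trien-1-one (not isolated; C5=C6 geometry immaterial) | O=C=C(Cc1c(OC)cc(OC)c(C)c1OC)/C(O[Si](C(C)C)(C(C)C)C(C)C)=C\C(OCC)=CC | intermediate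
17 | 5-ethoxy-6-methyl-3-(triisopropylsilyloxy)-2-[(2,4,6-trimethoxy-3-methylphenyl)methyl]cyclohexa-2,4-dien-1-one (racemic, not isolated) | O=C1C(Cc2c(OC)cc(OC)c(C)c2OC)=C(O[Si](C(C)C)(C(C)C)C(C)C)C=C(OCC)C1C | intermediate
18 | 3-ethoxy-2-methyl-6-[(2,4,6-trimethoxy-3-methylphenyl)methyl]-5-(triisopropylsilyloxy)phenol | COc1cc(OC)c(C)c(OC)c1Cc1c(O)c(C)c(OCC)cc1O[Si](C(C)C)(C(C)C)C(C)C | intermediate
19 | N-methoxy-N,2-dimethylpropanamide | CC(C)C(=O)N(C)OC | starting material
20 | dilithio species of 18: lithium phenoxide at C7, aryllithium on ring A between the two methoxy groups (not isolated) | [Li]c1c(OC)c(C)c(OC)c(Cc2c(O[Li])c(C)c(OCC)cc2O[Si](C(C)C)(C(C)C)C(C)C)c1OC | intermediate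
21 | 1-{3-[(4-ethoxy-2-hydroxy-3-methyl-6-(triisopropylsilyloxy)phenyl)methyl]-2,4,6-trimethoxy-5-methylphenyl}-2-methylpropan-1-one | COc1c(C(=O)C(C)C)c(OC)c(C)c(OC)c1Cc1c(O)c(C)c(OCC)cc1O[Si](C(C)C)(C(C)C)C(C)C | intermediate
22 | 1-{3-[(4-ethoxy-2,6-dihydroxy-3-methylphenyl)methyl]-2,4,6-trimethoxy-5-methylphenyl}-2-methylpropan-1-one | COc1c(C(=O)C(C)C)c(OC)c(C)c(OC)c1Cc1c(O)c(C)c(OCC)cc1O | intermediate
23 | 3,3-dimethylacrylic acid | CC(C)=CC(=O)O | starting material
24 | 1-[6-ethoxy-2,4-dihydroxy-5-methyl-3-({2,4,6-trimethoxy-3-methyl-5-(2-methylpropanoyl)phenyl}methyl)phenyl]-3-methylbut-2-en-1-one (not isolated) | COc1c(C(=O)C(C)C)c(OC)c(C)c(OC)c1Cc1c(O)c(C)c(OCC)c(C(=O)C=C(C)C)c1O | intermediate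
25 | 5-ethoxy-7-hydroxy-2,2,6-trimethyl-8-{[2,4,6-trimethoxy-3-methyl-5-(2-methylpropanoyl)phenyl]methyl}chroman-4-one | COc1c(C(=O)C(C)C)c(OC)c(C)c(OC)c1Cc1c(O)c(C)c(OCC)c2c1OC(C)(C)CC2=O | intermediate
26 | Mallopallidol | COc1c(C)c(O)c(C(=O)C(C)C)c(O)c1Cc1c(O)c(C)c(O)c2c1OC(C)(C)CC2=O | target

**Step count**

Total: 9 steps. Longest linear sequence: 8 steps (steps 1, 2, 3, 5, 6, 7, 8, 9); step 4 is a one-step branch.

**Steps most likely to fail**

Step 5. Cyclobutenone 13 is a vinylogous ester and may open more slowly than usual. At the temperature then needed, siloxyalkyne 9 may undergo oxygen-to-carbon silyl migration to a silylketene, or vinylketene 14 may dimerise or acylate phenol 18. The fallback generates 14 at or below room temperature by 1,4-dehydrochlorination instead of ring opening. Commercial ethyl 3-oxopentanoate is converted with triethyl orthoformate and catalytic H2SO4 into ethyl (E)-3-ethoxypent-2-enoate F1, which is saponified (KOH, aqueous EtOH) to (E)-3-ethoxypent-2-enoic acid F2 and turned with (COCl)2 and catalytic DMF into (E)-3-ethoxypent-2-enoyl chloride F3. Slow addition of F3 to 9 and Et3N in CH2Cl2 at 0 °C → rt should give 14 and, by the same [2+2] cycloaddition, vinylcyclobutenone 15. Warming 15 in toluene at 80 °C then completes the cascade. This fallback sets out from 9 and rejoins the route at 15, and so at 18.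

Step 6. Lithiation of ring A may be slow because both directing methoxy groups are buttressed by ortho substituents. Deprotonation may also stray to the bridging methylene, or the hindered aryllithium may deprotonate 19 instead of adding to it. The fallback is electrophilic: 18 is esterified at the C7 hydroxyl (isobutyryl chloride, Et3N, DMAP, CH2Cl2) to 3-ethoxy-2-methyl-6-[(2,4,6-trimethoxy-3-methylphenyl)methyl]-5-(triisopropylsilyloxy)phenyl 2-methylpropanoate F4. The ester deactivates ring B, and C4a sits between the triisopropylsilyloxy and ethoxy groups, so Friedel–Crafts acylation (isobutyryl chloride, SnCl4, CH2Cl2, −40 °C) should go to ring A and give 3-ethoxy-2-methyl-6-{[2,4,6-trimethoxy-3-methyl-5-(2-methylpropanoyl)phenyl]methyl}-5-(triisopropylsilyloxy)phenyl 2-methylpropanoate F5. Bu4NF in THF followed by aqueous LiOH removes the silyl ether and the ester. This fallback sets out from 18 and rejoins the route at 22.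

Step 8. In hot strong acid the electron-rich diarylmethane may be cleaved at the C8–CH2 bond by ipso-protonation of ring B before acylation occurs, or ethers may be lost early. The fallback builds ring C under mild acid and then base. C-acetylation of 22 at C4a (Ac2O, BF3·OEt2, CH2Cl2, rt) should give 1-{3-[(3-acetyl-4-ethoxy-2,6-dihydroxy-5-methylphenyl)methyl]-2,4,6-trimethoxy-5-methylphenyl}-2-methylpropan-1-one F6. Kabbe condensation of F6 with acetone and pyrrolidine (EtOH, reflux) then closes the chromanone by aldol condensation and oxa-Michael addition of the C8a hydroxyl. This fallback sets out from 22 and rejoins the route at 25.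

**Further compounds**

F1 | step 5 | ethyl (E)-3-ethoxypent-2-enoate | CCOC(=O)/C=C(/OCC)CC
F2 | step 5 | (E)-3-ethoxypent-2-enoic acid | OC(=O)/C=C(/OCC)CC
F3 | step 5 | (E)-3-ethoxypent-2-enoyl chloride | ClC(=O)/C=C(/OCC)CC
F4 | step 6 | 3-ethoxy-2-methyl-6-[(2,4,6-trimethoxy-3-methylphenyl)methyl]-5-(triisopropylsilyloxy)phenyl 2-methylpropanoate | CC(C)C(=O)Oc1c(C)c(OCC)cc(O[Si](C(C)C)(C(C)C)C(C)C)c1Cc1c(OC)cc(OC)c(C)c1OC
F5 | step 6 | 3-ethoxy-2-methyl-6-{[2,4,6-trimethoxy-3-methyl-5-(2-methylpropanoyl)phenyl]methyl}-5-(triisopropylsilyloxy)phenyl 2-methylpropanoate | CC(C)C(=O)Oc1c(C)c(OCC)cc(O[Si](C(C)C)(C(C)C)C(C)C)c1Cc1c(OC)c(C(=O)C(C)C)c(OC)c(C)c1OC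
F6 | step 8 | 1-{3-[(3-acetyl-4-ethoxy-2,6-dihydroxy-5-methylphenyl)methyl]-2,4,6-trimethoxy-5-methylphenyl}-2-methylpropan-1-one | COc1c(C(=O)C(C)C)c(OC)c(C)c(OC)c1Cc1c(O)c(C)c(OCC)c(C(C)=O)c1O
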